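**Remark on the chemistry:** daucane numbering is used for every bicyclic compound (ring B = C1–C2–C3–C4–C5; ring A = C5–C6–C7–C8–C9–C10–C1; C11–C13 = isopropyl group on C4; C14 = methyl on C8; C15 = methyl on C1). β is the face that carries C15, α the opposite face. The phenol of the acyl donor is assumed to need a silyl group during the esterification.

## Analysis of the target

Target 18 is the 6-O-(E)-p-coumarate of a daucane sesquiterpenoid: a cyclopentane ring B fused trans to a seven-membered ring A. It has four stereocentres, (1R,4R,5S,6S): the quaternary C1 with the C15 methyl, the tertiary carbinol C4 with hydroxyl and isopropyl, the ring-fusion methine C5 and the acyloxy carbon C6. The C15 methyl and the C4 hydroxyl lie on the β face; H5 and the C6 oxygen lie on the α face. Ring A carries a γ-acyloxy enone, C6(O)–C7=C8(CH3)–C9(=O), which is sensitive to base (vinylogous enolisation at C6, drift to a 1,4-dione). The coumarate adds a free phenol, a Michael acceptor and an (E)-alkene that would not survive hydrogenation, dissolving metals or photooxygenation. The hard points are the quaternary C1 next to the fusion methine in a trans-fused 5–7 system, the tertiary alcohol beside it, and oxygen at both C6 and C9 of a medium ring. The feature that the strategy uses is that C1, C10, C9, C8, C7 and C6 of ring A have the pattern of a para-disubstituted benzene: the C14 methyl on C8 is para to C1, which carries the chain C2–C3–C4. The seventh ring atom, C5, is bonded to that chain's oxygenated terminus C4. Ring A is therefore a toluene ring enlarged by the one carbon that also closes ring B.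

## Retrosynthetic reasoning

**C6–O ester bond.** 18 is taken back to its silyl ether 17 and then to diol 13 and the protected acid 16, which comes from 14. The ester is the most labile bond and the coumarate tolerates none of the earlier redox or photochemical steps, so it goes on last. The forward reaction has to acylate the secondary allylic C6 hydroxyl and leave the tertiary C4 hydroxyl alone.

**C9=O and C6–OH.** The γ-hydroxy enone of 13 is the base-rearranged form of endoperoxide 12, which comes from a sensitised photooxygenation across C6 and C9 of diene 11. Cutting both C–O bonds at once returns a plain C6=C7–C8=C9 diene and explains the position of the C7=C8 bond in the target. Forward, dioxygen must add to the α face, and the base must remove H9 and not H6.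

**C4–C11 bond.** 11 goes back to ketone 10 and an isopropyl organometallic. The cut is made here because the ketone is also the handle for the preceding step, and because a trans-fused ketone has one open face (α, past H5). Forward, addition must beat enolisation at the allylic C5–H.

**C1–C15 and C5–H.** The angular methyl and the fusion hydrogen of 10 are traced to the cyclopropane of ketone 9 by reductive opening of the C5–CH2 bond. 9 comes from carbinol 8 by oxidation, and 8 from allylic alcohol 7 by hydroxyl-directed methylene transfer to C1=C5. 7 is the enantioselective reduction product of enone 6. A direct asymmetric conjugate methylation of a tetrasubstituted enone is not dependable, so a C4 carbinol of defined configuration relays chirality to C1 and is then oxidised away.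

**C5–C1 and C5–C6 (key disconnection).** Achiral trienone 6 is the conjugated isomer of cycloheptatriene 5. 5 is the ring-opened form of norcaradiene 4, and 4 is the adduct of the acylcarbene from diazoketone 3 with its own aromatic ring. This removes both rings at once and leaves a benzene ring that already carries every ring A carbon with the methyl group in place. Forward, the carbenoid must add to the ipso–ortho bond and the proton shift must stop at the right isomer.

**Diazoketone.** 3 comes from acid chloride 2 and hence from acid 1 by a one-carbon diazo homologation, which is routine.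

## Alternatives that were turned down

**Alternative 1:** Ring A would be closed last, at C7–C8. Precursor A2 is a finished ring B (C1, C4 and C5 set, C4–OH silylated) whose C1 side chain ends in the enol silane of an ethyl ketone (C9, C8, C14) and whose C5 carries the enol silane of a methyl ketone (C6, C7). At a carbon anode the more substituted enol silane would be oxidised to a radical cation, C7 of the other would attack C8, and dione A1 would result.
- For it: both ring A oxygens (C6 and C9) arrive in the ring-closing step, the C14 methyl is in place, and the three ring B stereocentres are secured before the key step. On these points it is stronger than the chosen route.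
- Against it: a seven-membered ring is closed by a radical-cation coupling that competes with desilylation and intermolecular coupling. A2 is a densely substituted cyclopentane that needs a long stereocontrolled synthesis of its own. A1 still needs C7=C8 unsaturation between two ketones and then a chemo- and stereoselective reduction of the more hindered C6 ketone next to an epimerisable C5.
- Comparison: the chosen route reaches the complete bicyclic carbon skeleton, methyl included, in three steps from a commercial acid. It pays for this by building the stereocentres afterwards.

**Alternative 2:** Ring A would be made by a (5+2) cycloaddition that forms C1–C10 and C5–C6 together. An amine base would release a 3-oxidopyrylium dipole from acetoxypyranone A4; the dipole would add across the trisubstituted alkene of acyclic enone A5 to give oxygen-bridged adduct A3.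
- For it: it is convergent, it sets C1, C5 and C6 in one step, and the C9 enone with its C14 methyl and the C6 oxygen come ready-made. On convergency and on the ring A oxidation pattern it is stronger than the chosen route.
- Against it: the dipolarophile is a β,β-disubstituted acyclic enone that must form a quaternary carbon, so rate, regiochemistry and endo/exo selectivity are all in doubt. The adduct is racemic unless an asymmetric variant is found. Ring B still has to be closed at C3–C4 by adding a C3 nucleophile to the isopropyl ketone with control at C4, in the presence of an enone, and the ether bridge must be cleaved at C10.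
- Comparison: the chosen route fixes absolute configuration with a reagent-controlled reduction and closes both rings by an established reaction type.

**Alternative 3:** Ring B would be closed at C4–C5 by an intramolecular aldol reaction. Diketone A7, in which a conjugate addition has already created quaternary C1 on a cycloheptanone, would be enolised toward C5 under equilibrating base and add to the isopropyl ketone to give β-hydroxy ketone A6.
- For it: the chemistry is simple carbonyl chemistry, C1 can be set catalytically, and C4 and C5 settle under thermodynamic control (helped by a hydrogen bond or chelate between the C4 oxygen and the C6 carbonyl). For C4/C5 this is more secure than the kinetic protonation used in the chosen route.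
- Against it: A6 has a bare ring A. It lacks the C14 methyl, the C7=C8 bond and the C9 oxygen, and these would have to be installed at positions remote from the only handle (C6=O). The C6 ketone must also be reduced to the α-alcohol, and the β-hydroxy ketone can revert by retro-aldol cleavage.
- Comparison: in the chosen route ring A arrives with its methyl and a diene that becomes the C6–O / C7=C8 / C9=O array in two steps.

Key step: step 3

## Route

**Step 1**
Reactants: 1 3-(4-methylphenyl)propanoic acid
Product: 2 3-(4-methylphenyl)propanoyl chloride
Conditions: (COCl)2, cat. N,N-dimethylformamide, CH2Cl2, 0 °C to rt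
Reagents that add atoms: oxalyl chloride, ClC(=O)C(=O)Cl
Why: Standard acid chloride formation through Vilsmeier-type activation; the by-products are gases, so crude 2 can be used directly.

**Step 2**
Reactants: 2 3-(4-methylphenyl)propanoyl chloride
Product: 3 1-diazo-4-(4-methylphenyl)butan-2-one
Conditions: CH2N2 (excess), Et2O, 0 °C to rt
Reagents that add atoms: diazomethane, C=[N+]=[N-]
Why: Acylation of diazomethane (first stage of an Arndt–Eistert sequence); a second equivalent of diazomethane takes up the HCl released, which keeps 3 from becoming the chloromethyl ketone.

**Step 3**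
Reactants: 3 1-diazo-4-(4-methylphenyl)butan-2-one
Product: 6 6-methyl-3,4-dihydroazulen-1(2H)-one, via tricyclic norcaradiene ketone 4 (not isolated), via 6-methyl-3,8a-dihydroazulen-1(2H)-one 5 (not isolated)
Conditions: Rh2(OAc)4 (1 mol %), CH2Cl2, reflux, slow addition of 3; then Et3N, CH2Cl2, rt
Reagents that add atoms: none
Why: Rh2(OAc)4 expels N2 from 3 and forms an electrophilic rhodium carbenoid at C5, which cyclopropanates the ipso–ortho bond C1–C6 of the tolyl ring to give norcaradiene 4 (intramolecular Buchner reaction). Ring B closes in this event as a five-membered ring through the new C5–C1 bond; the two-carbon tether C2–C3 lets the carbenoid reach only the ipso–ortho bond, since addition further round the ring would need a strained bridged product. Ring A is then formed by enlargement and not by closure: thermal disrotatory 6π opening of 4 breaks C1–C6 and leaves C5, bonded to both, as the seventh ring atom of cycloheptatriene 5. Et3N removes the doubly activated C5–H of 5 and the extended enolate is reprotonated at C10, which brings C1=C5 into conjugation with the C4 ketone and leaves the C6=C7–C8=C9 diene of 6. The closest known reaction type is the Rh2(OAc)4-catalysed cyclisation of 1-diazo-4-arylbutan-2-ones to dihydroazulenones, the class to which 3 belongs. Product 6 is achiral, so no stereocentre has to be controlled; the one stereocentre of 5 (C5) is erased in the conjugation. The step needs chemoselectivity for arene addition over Wolff rearrangement, carbenoid dimerisation and aromatic substitution (which would end in a 2-tetralone): the electrophilic carboxylate catalyst, slow addition of 3 to the hot catalyst solution, the lack of any C–H bond placed for five-membered insertion and the exclusion of acid should secure it. Regioselectivity is given by the substrate, because the two ortho carbons of the para-disubstituted ring are equivalent, which also puts the methyl group on C8.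

**Step 4**
Reactants: 6 6-methyl-3,4-dihydroazulen-1(2H)-one
Product: 7 (S)-6-methyl-1,2,3,4-tetrahydroazulen-1-ol
Conditions: (R)-1-methyl-3,3-diphenyltetrahydro-1H,3H-pyrrolo[1,2-c][1,3,2]oxazaborole (20 mol %), catecholborane, toluene, −78 °C
Reagents that add atoms: none
Why: Corey–Bakshi–Shibata reduction: with the fully substituted alkenyl carbon C5 as the large group and the C3 methylene as the small one, the (R)-catalyst should deliver hydride to the face that gives the (S)-carbinol (C4–OH β). Catecholborane at low temperature reduces the carbonyl 1,2 and should leave the triene alone; this stereocentre only relays absolute configuration to C1 and is removed in step 6.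

**Step 5**
Reactants: 7 (S)-6-methyl-1,2,3,4-tetrahydroazulen-1-ol
Product: 8 (1S,3aR,8aS)-6-methyl-1,2,3,4-tetrahydro-3a,8a-methanoazulen-1-ol (cyclopropane CH2 across C1–C5, cis to the hydroxyl)
Conditions: Et2Zn, CH2I2, CH2Cl2, −20 to 0 °C
Reagents that add atoms: diiodomethane, ICI
Why: Hydroxyl-directed Simmons–Smith cyclopropanation (Furukawa conditions): the zinc alkoxide of 7 delivers the methylene to the adjacent, most electron-rich tetrasubstituted C1=C5 bond on the face of the oxygen, which sets C1 with its new carbon β (the future C15). The alkene next to the carbinol is the one expected to react in a conjugated polyenol, and only a small excess of carbenoid is used to spare the C6=C7–C8=C9 diene.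

**Step 6**
Reactants: 8 (1S,3aR,8aS)-6-methyl-1,2,3,4-tetrahydro-3a,8a-methanoazulen-1-ol
Product: 9 (3aR,8aS)-6-methyl-3,4-dihydro-3a,8a-methanoazulen-1(2H)-one
Conditions: Dess–Martin periodinane, pyridine, CH2Cl2, 0 °C to rt
Reagents that add atoms: none
Why: Dess–Martin oxidation of a secondary cyclopropyl carbinol under buffered, non-acidic conditions, which avoids cyclopropylcarbinyl cation chemistry; C5 is quaternary, so the new ketone cannot enolise toward the ring fusion.

**Step 7**
Reactants: 9 (3aR,8aS)-6-methyl-3,4-dihydro-3a,8a-methanoazulen-1(2H)-one
Product: 10 (3aR,8aR)-3a,6-dimethyl-3,3a,4,8a-tetrahydroazulen-1(2H)-one (trans ring fusion; C15 β, H5 α)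
Conditions: SmI2, THF–HMPA, t-BuOH, −78 °C; pH 7 buffer
Reagents that add atoms: none
Why: Reductive cleavage of an α-cyclopropyl ketone by samarium diiodide: the ketyl opens the exocyclic C5–CH2 bond, which is aligned with the carbonyl π system (the C1–C5 fusion bond lies in the plane of ring B and would give a bridgehead enolate), and the primary radical is reduced and protonated to the C15 methyl. The trienolate is expected to be protonated kinetically at C5 from the α face, away from the new methyl, which gives the trans fusion; this is also the fusion that the large ring A torsion angle about C1–C5 should favour for a fused five-membered ring. SmI2 is chosen over a dissolving metal because it should leave the conjugated diene alone.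

**Step 8**
Reactants: 10 (3aR,8aR)-3a,6-dimethyl-3,3a,4,8a-tetrahydroazulen-1(2H)-one
Product: 11 (1R,3aR,8aR)-3a,6-dimethyl-1-(propan-2-yl)-1,2,3,3a,4,8a-hexahydroazulen-1-ol (= (1R,4R,5R)-dauca-6,8-dien-4-ol; 4β-OH, 4α-isopropyl)
Conditions: i-PrMgCl, CeCl3, THF, −78 to 0 °C
Reagents that add atoms: isopropylmagnesium chloride, CC(C)[Mg]Cl
Why: 1,2-Addition of an organocerium reagent, which is nucleophilic but weakly basic and so suits a hindered ketone with an acidic, allylic α-hydrogen. Attack is expected from the α face, past H5 and away from the pseudo-axial C15 methyl on C1, which puts the isopropyl group α and the new hydroxyl β as in the target.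

**Step 9**
Reactants: 11 (1R,4R,5R)-dauca-6,8-dien-4-ol
Product: 12 (1R,4R,5S)-6α,9α-epidioxydauc-7-en-4-ol (peroxide bridge from C6 to C9 on the face of H5)
Conditions: O2, visible light, methylene blue (3,7-bis(dimethylamino)phenothiazin-5-ium chloride), MeOH–CH2Cl2, −20 °C
Reagents that add atoms: dioxygen, O=O
Why: [4+2] Cycloaddition of singlet oxygen to the s-cis diene held in ring A. The β face is screened by the pseudo-axial C15 methyl and by C4 with its hydroxyl, so dioxygen should add from the α face and set C6–O α; methanol as cosolvent suppresses hydroxyl-directed delivery to the β face. The photooxygenation is placed before the light- and oxidation-sensitive coumarate is attached.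

**Step 10**
Reactants: 12 (1R,4R,5S)-6α,9α-epidioxydauc-7-en-4-ol
Product: 13 (1R,4R,5S,6S)-4,6-dihydroxydauc-7-en-9-one
Conditions: Et3N, CH2Cl2, 0 °C to rt
Reagents that add atoms: none
Why: Kornblum–DeLaMare rearrangement: the amine removes the bridgehead hydrogen on C9 as the O–O bond breaks, which gives the C9 ketone conjugated with C7=C8 and leaves the C6–O bond, and so the 6α configuration, untouched. Abstraction at C9 and not at C6 is expected because H6 sits next to the fully substituted C4/C5 region and because the C4 hydroxyl can hydrogen-bond to the oxygen on C6 that becomes the alkoxide.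

**Step 11**
Reactants: 14 (E)-3-(4-hydroxyphenyl)prop-2-enoic acid (p-coumaric acid)
Product: 16 (E)-3-[4-(tert-butyldimethylsilyloxy)phenyl]prop-2-enoic acid, via bis-silylated silyl ester 15 (not isolated)
Conditions: TBSCl (2.4 equiv), imidazole, DMF, rt; then AcOH, THF–H2O, rt
Reagents that add atoms: tert-butyldimethylsilyl chloride, CC(C)(C)[Si](C)(C)Cl
Why: Silylation of both the phenol and the acid, then selective hydrolysis of the much more labile silyl ester under mild aqueous acid, which leaves the aryl silyl ether; the (E)-alkene is not affected.

**Step 12**
Reactants: 13 (1R,4R,5S,6S)-4,6-dihydroxydauc-7-en-9-one; 16 (E)-3-[4-(tert-butyldimethylsilyloxy)phenyl]prop-2-enoic acid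
Product: 17 (1R,4R,5S,6S)-4-hydroxy-9-oxodauc-7-en-6-yl (E)-3-[4-(tert-butyldimethylsilyloxy)phenyl]prop-2-enoate
Conditions: DCC, 4-(dimethylamino)pyridine (cat.), CH2Cl2, 0 °C to rt
Reagents that add atoms: none
Why: Steglich esterification: the activated acid is passed by the pyridine catalyst to the secondary allylic C6 hydroxyl, while the tertiary C4 hydroxyl is too hindered to be acylated; no stereocentre is touched and the (E)-geometry is kept.

**Step 13**
Reactants: 17 (1R,4R,5S,6S)-4-hydroxy-9-oxodauc-7-en-6-yl (E)-3-[4-(tert-butyldimethylsilyloxy)phenyl]prop-2-enoate
Product: 18 (1R,4R,5S,6S)-4-hydroxy-9-oxodauc-7-en-6-yl (E)-3-(4-hydroxyphenyl)prop-2-enoate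
Conditions: TBAF, AcOH, THF, 0 °C
Reagents that add atoms: none
Why: Fluoride cleavage of the aryl silyl ether; acetic acid protonates the phenoxide at once, so neither the cinnamate ester nor the base-sensitive γ-acyloxy enone should be attacked.

## Compound list

1 | 3-(4-methylphenyl)propanoic acid | Cc1ccc(CCC(O)=O)cc1 | starting material
2 | 3-(4-methylphenyl)propanoyl chloride | Cc1ccc(CCC(Cl)=O)cc1 | intermediate
3 | 1-diazo-4-(4-methylphenyl)butan-2-one | Cc1ccc(CCC(=O)C=[N+]=[N-])cc1 | intermediate
4 | tricyclic norcaradiene ketone (racemic; C5 bonded to C1 and C6, diene C7=C8–C9=C10) | O=C1CCC23C=CC(C)=CC2C13 | intermediate (not isolated)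
5 | 6-methyl-3,8a-dihydroazulen-1(2H)-one (racemic) | O=C1CCC2=CC=C(C)C=CC12 | intermediate (not isolated)
6 | 6-methyl-3,4-dihydroazulen-1(2H)-one | CC1=CCC2=C(C=C1)C(=O)CC2 | intermediate
7 | (S)-6-methyl-1,2,3,4-tetrahydroazulen-1-ol | CC1=CCC2=C(C=C1)[C@@H](O)CC2 | intermediate
8 | (1S,3aR,8aS)-6-methyl-1,2,3,4-tetrahydro-3a,8a-methanoazulen-1-ol | CC1=CC[C@@]23CC[C@H](O)[C@]2(C=C1)C3 | intermediate
9 | (3aR,8aS)-6-methyl-3,4-dihydro-3a,8a-methanoazulen-1(2H)-one | CC1=CC[C@@]23CCC(=O)[C@]2(C=C1)C3 | intermediate
10 | (3aR,8aR)-3a,6-dimethyl-3,3a,4,8a-tetrahydroazulen-1(2H)-one | CC1=CC[C@@]2(C)CCC(=O)[C@@H]2C=C1 | intermediate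
11 | (1R,3aR,8aR)-3a,6-dimethyl-1-(propan-2-yl)-1,2,3,3a,4,8a-hexahydroazulen-1-ol | CC1=CC[C@@]2(C)CC[C@@](O)(C(C)C)[C@@H]2C=C1 | intermediate
12 | (1R,4R,5S)-6α,9α-epidioxydauc-7-en-4-ol | CC1=C[C@@H]2OO[C@H]1C[C@@]3(C)CC[C@@](O)(C(C)C)[C@H]23 | intermediate
13 | (1R,4R,5S,6S)-4,6-dihydroxydauc-7-en-9-one | CC1=C[C@H](O)[C@@H]2[C@](C)(CC[C@@]2(O)C(C)C)CC1=O | intermediate
14 | (E)-3-(4-hydroxyphenyl)prop-2-enoic acid (p-coumaric acid) | OC(=O)/C=C/c1ccc(O)cc1 | starting material
15 | tert-butyldimethylsilyl (E)-3-[4-(tert-butyldimethylsilyloxy)phenyl]prop-2-enoate | CC(C)(C)[Si](C)(C)OC(=O)/C=C/c1ccc(O[Si](C)(C)C(C)(C)C)cc1 | intermediate (not isolated)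
16 | (E)-3-[4-(tert-butyldimethylsilyloxy)phenyl]prop-2-enoic acid | OC(=O)/C=C/c1ccc(O[Si](C)(C)C(C)(C)C)cc1 | intermediate
17 | (1R,4R,5S,6S)-4-hydroxy-9-oxodauc-7-en-6-yl (E)-3-[4-(tert-butyldimethylsilyloxy)phenyl]prop-2-enoate | CC1=C[C@H](OC(=O)/C=C/c2ccc(O[Si](C)(C)C(C)(C)C)cc2)[C@@H]2[C@](C)(CC[C@@]2(O)C(C)C)CC1=O | intermediate
18 | (1R,4R,5S,6S)-4-hydroxy-9-oxodauc-7-en-6-yl (E)-3-(4-hydroxyphenyl)prop-2-enoate | CC1=C[C@H](OC(=O)/C=C/c2ccc(O)cc2)[C@@H]2[C@](C)(CC[C@@]2(O)C(C)C)CC1=O | target

## Step count and least certain steps

Total step count: 13. Longest linear sequence: 12 steps (steps 1–10, 12 and 13, from 1); step 11 prepares the acyl donor.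

**Step 3 (key step).** The most likely failure is diversion of the carbenoid or of the labile norcaradiene/cycloheptatriene pair. Aromatic substitution or traces of acid would lead to a tetralone, too high a concentration to carbenoid dimers, and the base treatment can let the proton keep migrating round ring A to give double-bond isomers of 6. The fallback makes the same C5–C1 and C5–C6 bonds on a ring that is no longer aromatic, so the carbenoid meets only an ordinary alkene. It sets out from 1. Birch reduction (Li, liquid NH3, t-BuOH) should give 3-(4-methylcyclohexa-1,4-dien-1-yl)propanoic acid F1. Activation with ethyl chloroformate and Et3N gives the mixed ethyl carbonic anhydride F2 in the flask, and diazomethane converts it into 1-diazo-4-(4-methylcyclohexa-1,4-dien-1-yl)butan-2-one F3. Rh2(OAc)4 then effects intramolecular cyclopropanation of the alkene that carries the tether, giving the tricyclic cyclopropyl ketone F4. Bromine adds to the remaining C8=C9 bond to give the 8,9-dibromide F5, and double dehydrobromination with DBU generates 4, which opens and is conjugated by the same base. The fallback comes back to the route at 6.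

**Step 7.** The most likely failure is protonation of the extended samarium enolate at the wrong place: from the β face (cis ring fusion) or at C7 or C9 (the diene drifts into conjugation with the ketone). Over-reduction by excess reagent is a further risk. The fallback separates ring opening from protonation and avoids electron transfer. It sets out from 9. Iodotrimethylsilane made in the flask (TMSCl, NaI, MeCN, −20 °C) should open the activated cyclopropane at its CH2 carbon to give the γ-iodo silyl enol ether 15-iodo-4-(trimethylsilyloxy)-11,12,13-trinordauca-4,6,8-triene F6. Buffered hydrolysis protonates C5 on the face opposite the bulky iodomethyl group and gives the trans-fused γ-iodo ketone F7. Tin hydride reduction (Bu3SnH, azobisisobutyronitrile, toluene, 80 °C) turns CH2I into the C15 methyl. The fallback comes back at 10.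

**Step 8.** The most likely failure is enolisation at the doubly activated C5–H, or hydride transfer from the secondary organometallic, in place of addition. The fallback uses a smaller sp2 nucleophile that cannot transfer hydride. It sets out from 10. 2-Propenylmagnesium bromide with CeCl3 should give the 4α-(prop-1-en-2-yl) carbinol F8 with the same facial preference, and hydrogenation with RhCl(PPh3)3 under H2, which prefers the unhindered 1,1-disubstituted alkene over the ring diene, saturates the side chain. The fallback comes back at 11.

**Step 9.** The most likely failure is poor facial selectivity: hydrogen bonding to the C4 hydroxyl, or the α-oriented isopropyl group near C6, could send dioxygen to the β face. An ene reaction at the trisubstituted C8=C9 bond is a lesser risk. The fallback corrects C6 by inversion and not by substrate control. It sets out from 11. If the 6β,9β-endoperoxide F9 predominates, it is rearranged with Et3N as in step 10 to the 6-epimeric hydroxy enone F10, and F10 is esterified with 16 under Mitsunobu conditions (PPh3, diisopropyl azodicarboxylate, THF, 0 °C) with inversion at C6. The fallback comes back at 17.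

**Step 10.** The most likely failure is loss of regiocontrol in the base-induced fragmentation (removal of H6, giving the 6-keto-9-hydroxy isomer) or further base-induced isomerisation of the γ-hydroxy enone to the saturated 1,4-diketone. The fallback separates O–O cleavage from oxidation. It sets out from 12. Thiourea in methanol reduces the peroxide to the cis-enediol (1R,4R,5S,6S)-dauc-7-ene-4,6α,9α-triol F11, and MnO2 in CH2Cl2 should oxidise the less hindered allylic C9 hydroxyl in preference to the C6 hydroxyl beside the congested C4/C5 region. The fallback comes back at 13.

## Further compounds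

F1 | step 3 | 3-(4-methylcyclohexa-1,4-dien-1-yl)propanoic acid | CC1=CCC(CCC(O)=O)=CC1
F2 | step 3 | ethyl carbonic 3-(4-methylcyclohexa-1,4-dien-1-yl)propanoic anhydride | CCOC(=O)OC(=O)CCC1=CCC(C)=CC1
F3 | step 3 | 1-diazo-4-(4-methylcyclohexa-1,4-dien-1-yl)butan-2-one | CC1=CCC(CCC(=O)C=[N+]=[N-])=CC1
F4 | step 3 | tricyclic cyclopropyl ketone (racemic; C5 bonded to C1 and C6, alkene C8=C9) | O=C1CCC23CC=C(C)CC2C13
F5 | step 3 | 8,9-dibromide of the tricyclic cyclopropyl ketone (racemic) | O=C1CCC23CC(Br)C(C)(Br)CC2C13
F6 | step 7 | 15-iodo-4-(trimethylsilyloxy)-11,12,13-trinordauca-4,6,8-triene | CC1=CC[C@@]2(CI)CCC(O[Si](C)(C)C)=C2C=C1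
F7 | step 7 | trans-fused 3a-(iodomethyl)-6-methyl-3,3a,4,8a-tetrahydroazulen-1(2H)-one | CC1=CC[C@@]2(CI)CCC(=O)[C@@H]2C=C1
F8 | step 8 | trans-fused 3a,6-dimethyl-1-(prop-1-en-2-yl)-1,2,3,3a,4,8a-hexahydroazulen-1-ol (4β-OH) | CC1=CC[C@@]2(C)CC[C@@](O)(C(C)=C)[C@@H]2C=C1
F9 | step 9 | 6β,9β-epidioxydauc-7-en-4-ol | CC1=C[C@H]2OO[C@@H]1C[C@@]3(C)CC[C@@](O)(C(C)C)[C@H]23
F10 | step 9 | 6-epimer of 13 (4β,6β-dihydroxydauc-7-en-9-one) | CC1=C[C@@H](O)[C@@H]2[C@](C)(CC[C@@]2(O)C(C)C)CC1=O
F11 | step 10 | (1R,4R,5S,6S)-dauc-7-ene-4,6α,9α-triol | CC1=C[C@H](O)[C@@H]2[C@](C)(CC[C@@]2(O)C(C)C)C[C@@H]1O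
A1 | alternative 1 | 4-(trimethylsilyloxy)daucane-6,9-dione (either C8 epimer) | C[C@H]1C(=O)C[C@@]2(C)CC[C@@](O[Si](C)(C)C)(C(C)C)[C@@H]2C(=O)C1
A2 | alternative 1 | 7,8-seco bis(enol silane): ring B with the 2-(trimethylsilyloxy)but-2-enyl chain on C1, the 1-(trimethylsilyloxy)ethenyl group on C5 and the silyl ether on C4 | CC=C(O[Si](C)(C)C)C[C@@]1(C)CC[C@@](O[Si](C)(C)C)(C(C)C)[C@@H]1C(O[Si](C)(C)C)=C
A3 | alternative 2 | C6–O–C10 bridged (5+2) cycloadduct with the C1 methyl, the 2-(tert-butyldimethylsilyloxy)ethyl chain and the C4 isopropyl ketone | CC1=C[C@@H]2O[C@H](C1=O)[C@@](C)(CCO[Si](C)(C)C(C)(C)C)[C@@H]2C(=O)C(C)C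
A4 | alternative 2 | 6-acetoxy-4-methyl-2H-pyran-3(6H)-one | CC1=CC(OC(C)=O)OCC1=O
A5 | alternative 2 | (E)-7-(tert-butyldimethylsilyloxy)-2,5-dimethylhept-4-en-3-one | CC(C)C(=O)/C=C(\C)CCO[Si](C)(C)C(C)(C)C
A6 | alternative 3 | 4-hydroxy-14-nordaucan-6-one (C1, C4 and C5 as in the target) | CC(C)[C@]1(O)CC[C@]2(C)CCCCC(=O)[C@@H]12
A7 | alternative 3 | 3-methyl-3-(4-methyl-3-oxopentyl)cycloheptan-1-one (C1 as in the target) | CC(C)C(=O)CC[C@]1(C)CCCCC(=O)C1
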